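**Strategy.** The route rests on one disconnection: the C19–O bond of the lactone bridge, made by functionalising the unactivated 4β-methyl of a carnosic-acid-derived C20 carboxamide. Photolysis of its N-iodo derivative lets the amidyl radical on C20 pull a hydrogen from C19, the methyl that sits 1,3-diaxial to C20 on the β-face of chair ring A (C10 and C4 both axial). Iodine transfer and O-closure give the six-membered C4–C19–O–C20–C10–C5 lactone and make C4 stereogenic in one operation. The precursor is the 7-oxo C20 primary amide with 12-OMe and an 11-acetate. Afterwards the lactone carbonyl is moved from C20 to C19 and C14 is oxygenated.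

Key step: step 6

Remark on the protecting group: O11 of the key-step substrate is carried as an acetate, not as an ether with benzylic or other activated C–H bonds, because such hydrogens would lie within reach of the C20 amidyl radical and would be at risk in the oxidising iodine medium; the acetate also deactivates ring C and is removed by the hydride of step 7 without an extra step.

Remark on stereochemistry: all compounds keep the 5α-H and 10β-C20 of carnosic acid; from compound 11 on, C19 is the 4β (axial) carbon cis to C20 and C18 is the 4α methyl; the target is (4S,5R,10R).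

**Step 1**
Reactants: 1 carnosic acid
Product: 2 carnosic acid γ-lactone (12-hydroxyabieta-8,11,13-trien-20,11-olide)
Conditions: DCC, DMAP (cat.), CH2Cl2, 0 °C to rt, Ar
Reagents that add atoms: none
Why: Steglich-type carbodiimide activation of the C20 acid is trapped intramolecularly by the peri C11 phenol (5-exo-trig; O12 cannot reach C20), so one operation masks the acid and O11 together as a benzofuranone and singles out O12; no stereocentre is involved.

**Step 2**
Reactants: 2 carnosic acid γ-lactone; 3 iodomethane
Product: 4 12-methoxyabieta-8,11,13-trien-20,11-olide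
Conditions: MeI, K2CO3, acetone, rt
Reagents that add atoms: iodomethane, CI
Why: Williamson etherification of the only free hydroxyl (O12), so the regiochemistry of the methylation is fixed by the structure and does not depend on a rate difference between the two phenols.

**Step 3**
Reactants: 4 12-methoxyabieta-8,11,13-trien-20,11-olide
Product: 5 12-methoxy-7-oxoabieta-8,11,13-trien-20,11-olide
Conditions: CrO3, AcOH/H2O, rt
Reagents that add atoms: chromium trioxide, O=[Cr](=O)=O
Why: Chromium(VI) benzylic oxidation converts the C7 methylene, para-activated by the C12 methoxy through C8, into the aryl ketone; with O11 and C20 tied in the lactone there is no phenol to be oxidised and no free C20 carboxyl or amide that could capture C7 in a carnosol-type closure.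

**Step 4**
Reactants: 5 12-methoxy-7-oxoabieta-8,11,13-trien-20,11-olide; 6 ammonia
Product: 7 11-hydroxy-12-methoxy-7-oxoabieta-8,11,13-trien-20-amide
Conditions: NH3 (liq., excess), THF, sealed vessel, rt to 50 °C
Reagents that add atoms: ammonia, N
Why: Aminolysis of an aryl ester: ammonia opens the strained five-membered phenolic lactone at C20 with the C11 phenoxide as leaving group, which gives the primary amide and frees O11 without separate activation of the hindered acid.

**Step 5**
Reactants: 7 11-hydroxy-12-methoxy-7-oxoabieta-8,11,13-trien-20-amide; 8 acetic anhydride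
Product: 9 11-acetoxy-12-methoxy-7-oxoabieta-8,11,13-trien-20-amide
Conditions: Ac2O, pyridine, DMAP (cat.), CH2Cl2, 0 °C to rt
Reagents that add atoms: acetic anhydride, CC(=O)OC(C)=O
Why: DMAP-catalysed O-acetylation of the phenol (the primary amide should not be acylated under these conditions) puts on O11 a group that has no activated C–H bond, makes ring C electron-poorer and is cleaved later by hydride.

**Step 6**
Reactants: 9 11-acetoxy-12-methoxy-7-oxoabieta-8,11,13-trien-20-amide
Product: 13 11-acetoxy-12-methoxy-7-oxoabieta-8,11,13-trien-20,19-olide, via N-iodoamide 10 (not isolated), via 19-iodo amide 11 (not isolated), via iminolactone 12 (not isolated)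
Conditions: PhI(OAc)2, I2 (premixed), CH2Cl2, visible light, rt; then H2O/THF
Reagents that add atoms: water, O
Why: Acetyl hypoiodite formed from PhI(OAc)2 and I2 N-iodinates the primary amide, visible light cleaves the N–I bond, and the amidyl radical on C20 takes a hydrogen from C19 through a seven-membered transition state (1,6-shift), after which the C19 radical is capped by iodine and the amide oxygen displaces iodide to give the iminolactone that water hydrolyses to the lactone. The closest known reaction type is the Barton/Hofmann–Löffler–Freytag photolysis of N-iodoamides to lactones, including its use on diterpenoid amides whose C4 and C10 substituents are 1,3-diaxial. The one ring formed (C4–C19–O–C20–C10–C5) closes by 6-exo-tet O-alkylation at C19. C4 becomes a stereocentre with C19 β because only the axial methyl on the face of C20 can be reached, so its configuration is dictated by the existing C5 and C10 centres, and the equatorial C18 methyl is left untouched. The step needs C19 to win over the syn-axial C2β–H and C6β–H and over ring C: the 1,3-diaxial methyl should lie beside the π-type radical orbital on nitrogen while the syn-axial ring hydrogens lie in the amide plane, C6–H is α to the C7 ketone and polarity-mismatched, and C7 carries no hydrogen. The acetate on O11 has no activated C–H within reach of the radical and, together with the C7 ketone, deactivates ring C towards electrophilic iodine and towards attack by nitrogen.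

**Step 7**
Reactants: 13 11-acetoxy-12-methoxy-7-oxoabieta-8,11,13-trien-20,19-olide
Product: 14 12-methoxyabieta-8,11,13-triene-7,11,19,20-tetraol (mixture of C7 epimers)
Conditions: LiAlH4, THF, 0 °C to reflux; Na2SO4·10H2O quench
Reagents that add atoms: none
Why: Lithium aluminium hydride reduction opens the lactone to the 19,20-diol, cleaves the aryl acetate and reduces the C7 ketone; the new C7 carbinol centre forms without control as an epimer mixture, which is harmless because C7 returns to the ketone in step 9, and the basic quench avoids ionisation of the benzylic alcohol.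

**Step 8**
Reactants: 14 12-methoxyabieta-8,11,13-triene-7,11,19,20-tetraol
Product: 15 7,19,20-trihydroxy-12-methoxyabieta-8,12-diene-11,14-dione (mixture of C7 epimers)
Conditions: Fremy's salt (2.2 equiv), aq. KH2PO4, acetone, rt
Reagents that add atoms: potassium nitrosodisulfonate (Fremy's salt), [K+].[K+].[O]N(S(=O)(=O)[O-])S(=O)(=O)[O-]
Why: Teuber oxidation: the C11 phenol, whose para position C14 is the only unsubstituted ring position, is oxidised to the 11,14-para-quinone, which places the missing oxygen on C14 while the alcohols are left alone.

**Step 9**
Reactants: 15 7,19,20-trihydroxy-12-methoxyabieta-8,12-diene-11,14-dione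
Product: 16 12-methoxy-7,11,14-trioxoabieta-8,12-dien-19,20-olide (lactone carbonyl on C19)
Conditions: TEMPO (cat.), PhI(OAc)2 (3.5 equiv), CH2Cl2, rt
Reagents that add atoms: none
Why: Nitroxyl/oxoammonium oxidative lactonisation: the C19 carbinol, expected to be less encumbered than the C20 carbinol wedged between C1 and the peri C11 carbonyl, should be oxidised first to the aldehyde, the C20 hydroxyl closes the lactol and a second oxidation gives the lactone with its carbonyl on C19, while the same reagent returns the C7 carbinol to the ketone; no stereocentre changes.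

**Step 10**
Reactants: 16 12-methoxy-7,11,14-trioxoabieta-8,12-dien-19,20-olide
Product: 17 11,14-dihydroxy-12-methoxy-7-oxoabieta-8,11,13-trien-19,20-olide (target)
Conditions: Na2S2O4, H2O/EtOAc, rt, Ar
Reagents that add atoms: none
Why: Dithionite reduction of the quinone to the hydroquinone, which is stabilised by the hydrogen bond between the C14 hydroxyl and the C7 ketone, completes the target.

**Compound list**

1 | carnosic acid (11,12-dihydroxyabieta-8,11,13-trien-20-oic acid, 5S,10R) | Oc1c(O)c2c(cc1C(C)C)CC[C@@H]1[C@]2(C(=O)O)CCCC1(C)C | starting material
2 | carnosic acid γ-lactone (12-hydroxyabieta-8,11,13-trien-20,11-olide) | Oc1c(O3)c2c(cc1C(C)C)CC[C@@H]1[C@]2(C3=O)CCCC1(C)C | intermediate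
3 | iodomethane | CI | starting material
4 | 12-methoxyabieta-8,11,13-trien-20,11-olide | COc1c(O3)c2c(cc1C(C)C)CC[C@@H]1[C@]2(C3=O)CCCC1(C)C | intermediate
5 | 12-methoxy-7-oxoabieta-8,11,13-trien-20,11-olide | COc1c(O3)c2c(cc1C(C)C)C(=O)C[C@@H]1[C@]2(C3=O)CCCC1(C)C | intermediate
6 | ammonia | N | starting material
7 | 11-hydroxy-12-methoxy-7-oxoabieta-8,11,13-trien-20-amide | COc1c(O)c2c(cc1C(C)C)C(=O)C[C@@H]1[C@]2(C(N)=O)CCCC1(C)C | intermediate
8 | acetic anhydride | CC(=O)OC(C)=O | starting material
9 | 11-acetoxy-12-methoxy-7-oxoabieta-8,11,13-trien-20-amide (key-step precursor) | COc1c(OC(C)=O)c2c(cc1C(C)C)C(=O)C[C@@H]1[C@]2(C(N)=O)CCCC1(C)C | intermediate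
10 | N-iodo derivative of 9 | COc1c(OC(C)=O)c2c(cc1C(C)C)C(=O)C[C@@H]1[C@]2(C(=O)NI)CCCC1(C)C | intermediate
11 | 11-acetoxy-19-iodo-12-methoxy-7-oxoabieta-8,11,13-trien-20-amide (C19 = 4β carbon) | COc1c(OC(C)=O)c2c(cc1C(C)C)C(=O)C[C@@H]1[C@]2(C(N)=O)CCC[C@]1(C)CI | intermediate
12 | 11-acetoxy-20-imino-12-methoxy-19,20-epoxyabieta-8,11,13-trien-7-one (iminolactone) | COc1c(OC(C)=O)c2c(cc1C(C)C)C(=O)C[C@@H]1[C@]23CCC[C@]1(C)COC3=N | intermediate
13 | 11-acetoxy-12-methoxy-7-oxoabieta-8,11,13-trien-20,19-olide (lactone carbonyl on C20; key-step product) | COc1c(OC(C)=O)c2c(cc1C(C)C)C(=O)C[C@@H]1[C@]23CCC[C@]1(C)COC3=O | intermediate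
14 | 12-methoxyabieta-8,11,13-triene-7,11,19,20-tetraol (C7 epimers) | COc1c(O)c2c(cc1C(C)C)C(O)C[C@@H]1[C@]2(CO)CCC[C@]1(C)CO | intermediate
15 | 7,19,20-trihydroxy-12-methoxyabieta-8,12-diene-11,14-dione (C7 epimers) | COC1C(=O)C2=C(C(=O)C=1C(C)C)C(O)C[C@@H]1[C@]2(CO)CCC[C@]1(C)CO | intermediate
16 | 12-methoxy-7,11,14-trioxoabieta-8,12-dien-19,20-olide (lactone carbonyl on C19) | COC1C(=O)C2=C(C(=O)C=1C(C)C)C(=O)C[C@@H]1[C@]23CCC[C@]1(C)C(=O)OC3 | intermediate
17 | 11,14-dihydroxy-12-methoxy-7-oxoabieta-8,11,13-trien-19,20-olide, (4S,5R,10R) | COc1c(O)c2c(c(O)c1C(C)C)C(=O)C[C@@H]1[C@]23CCC[C@]1(C)C(=O)OC3 | target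

Total step count: 10. Longest linear sequence: 10 steps, from carnosic acid 1.

**Steps most likely to fail**

Step 6. Several processes can divert the amide. The N-iodo or N-iodanyl amide may rearrange ionically, with the tertiary benzylic C10 migrating to nitrogen, before the radical chain starts. The amidyl radical may fragment with loss of the benzylic C10 radical, or take the syn-axial C2β hydrogen instead of a C19 hydrogen. Closure may also occur through nitrogen instead of oxygen. The fallback keeps the same C20-amidyl hydrogen transfer, which the disconnection requires, but removes the iodine(III) oxidant and separates halogenation from ring closure; it therefore answers the ionic diversions, not a wrong choice of hydrogen. It sets out from 9, which is N-chlorinated (t-BuOCl, CH2Cl2, 0 °C, dark) to the N-chloro amide F1. Irradiation in degassed benzene runs a redox-neutral chlorine-atom-transfer chain that should leave the halogen on C19 and give the isolable 19-chloro amide F2, in which the site of hydrogen transfer can be checked before more material is committed. Silver triflate in aqueous acetone then forces O-closure through iminolactone 12, which is hydrolysed in the same pot, and the route is rejoined at 13.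

Step 9. The oxoammonium ion may attack the C20 carbinol first, which would put the lactone carbonyl back on C20; this is the least certain selectivity outside the key step. The fallback replaces the direct oxidative lactonisation by a protection-based sequence that uses the same difference in accessibility in the opposite sense. It sets out from 15, whose more accessible primary hydroxyl (C20 in this failure case) is capped with TBDPSCl/imidazole to give the 20-O-silyl ether F3. TEMPO/PhI(OAc)2 in MeCN/H2O then oxidises the remaining C19 carbinol to the carboxylic acid and the C7 carbinol to the ketone, giving the silyloxy acid F4. HF·pyridine releases the hydroxy acid F5, which should lactonise across the 1,3-diaxial positions (PPTS if needed), and the route is rejoined at 16.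

Step 4. Ammonia may add too slowly to the shielded C20 carbonyl, or the hydroxy amide may close back to the lactone with loss of ammonia on concentration. The fallback makes the amide through the acid chloride after the phenol has been masked. It sets out from 5, which is saponified (LiOH, aq. THF) to the hydroxy acid F6. Ac2O/pyridine acetylates the phenol to the 11-acetoxy acid F7; should the hindered acid be activated instead, the material only returns to 5. Oxalyl chloride with catalytic DMF gives the acid chloride F8, and ammonia in THF at low temperature converts it into the amide, so the route is rejoined at 9 without passing through 7.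

**Further compounds**

F1 | step 6 | N-chloro derivative of 9 | COc1c(OC(C)=O)c2c(cc1C(C)C)C(=O)C[C@@H]1[C@]2(C(=O)NCl)CCCC1(C)C
F2 | step 6 | 11-acetoxy-19-chloro-12-methoxy-7-oxoabieta-8,11,13-trien-20-amide | COc1c(OC(C)=O)c2c(cc1C(C)C)C(=O)C[C@@H]1[C@]2(C(N)=O)CCC[C@]1(C)CCl
F3 | step 9 | 20-(tert-butyldiphenylsilyloxy)-7,19-dihydroxy-12-methoxyabieta-8,12-diene-11,14-dione | COC1C(=O)C2=C(C(=O)C=1C(C)C)C(O)C[C@@H]1[C@]2(CO[Si](c3ccccc3)(c3ccccc3)C(C)(C)C)CCC[C@]1(C)CO
F4 | step 9 | 20-(tert-butyldiphenylsilyloxy)-12-methoxy-7,11,14-trioxoabieta-8,12-dien-19-oic acid | COC1C(=O)C2=C(C(=O)C=1C(C)C)C(=O)C[C@@H]1[C@]2(CO[Si](c3ccccc3)(c3ccccc3)C(C)(C)C)CCC[C@]1(C)C(=O)O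
F5 | step 9 | 20-hydroxy-12-methoxy-7,11,14-trioxoabieta-8,12-dien-19-oic acid | COC1C(=O)C2=C(C(=O)C=1C(C)C)C(=O)C[C@@H]1[C@]2(CO)CCC[C@]1(C)C(=O)O
F6 | step 4 | 11-hydroxy-12-methoxy-7-oxoabieta-8,11,13-trien-20-oic acid | COc1c(O)c2c(cc1C(C)C)C(=O)C[C@@H]1[C@]2(C(=O)O)CCCC1(C)C
F7 | step 4 | 11-acetoxy-12-methoxy-7-oxoabieta-8,11,13-trien-20-oic acid | COc1c(OC(C)=O)c2c(cc1C(C)C)C(=O)C[C@@H]1[C@]2(C(=O)O)CCCC1(C)C
F8 | step 4 | 11-acetoxy-12-methoxy-7-oxoabieta-8,11,13-trien-20-oyl chloride | COc1c(OC(C)=O)c2c(cc1C(C)C)C(=O)C[C@@H]1[C@]2(C(=O)Cl)CCCC1(C)C
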